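The slowness of this flask hangs on one concentration, that of free nucleophile.

    electrophile + nucleophile → acid set free + target (k1 = 4.69 × 10⁻⁴ M⁻¹ s⁻¹)
    nucleophile + acid set free ⇌ protonated nucleophile, settled at all times (K2 = 19800 M⁻¹)
    acid set free + free base ⇌ salt of the base, settled at all times (K3 = 72000 M⁻¹)
    acid set free → by-product carried off (k4 = 3.01 × 10⁻⁴ s⁻¹)
    electrophile + target ⇌ idle adduct, settled at all times (K5 = 12.7 M⁻¹)

electrophile 1.0 M; protonated nucleophile 2.00 equiv; time 2.5 h

- a species is counted by the electrophile in it: one idle adduct counts as two
- amounts and yields of target count idle adduct too
- the amount of free base is what is sought; it is there from the start
- in an amount of target, one idle adduct counts as one target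
- what has gone from electrophile into another species counts as reacted, even if it can come back
- run time (flask): 2.5 h

- the equivalents of free base at which the part of the electrophile that has reacted at 2.5 h is just 50%

My first thought is that the 2.00 equiv of protonated nucleophile is a reservoir, which makes the coupling pseudo-first-order in electrophile. But that form does not couple, and the free base must take its proton. It can, because the base binds acid more strongly than the nucleophile does (72000 M⁻¹ against 19800 M⁻¹). So free nucleophile is what the base releases, and free base is the limiting reagent.

Each turnover consumes one nucleophile and sets free one acid, which takes up a second nucleophile or base, so a turnover costs two base. Time gives no relief: the half-life of nucleophile by step 1, with the other concentrations as charged, is 0.41 h, far shorter than the run of 2.5 h.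

One objection is that acid lost by step 4 hands a nucleophile back, and its half-life of 0.64 h is also shorter than the run. But that clock acts on free acid. Where free nucleophile and free acid stand about equal, free acid is about 0.0101 M, and held over the whole run that gives my rough estimate of 0.0272 M carried off.

A second objection is that reacted electrophile is not turnover, since step 5 is strong (its constant times the starting electrophile is 13). At 50% reacted, free electrophile is 0.500 M, and the balance of step 5 gives 0.232 M of idle adduct. That leaves 0.268 M as the paid turnover, the turnover the base must pay for. The paid turnover is about ten times my estimate of acid carried off, so I set that estimate aside and commit to 0.536 equiv of base.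

The forecast is also 0.54 equiv: “each turnover uses two nucleophile equivalents' worth of base”.

The simulation gives 0.532 equiv. In that flask 0.174% of the charged free base is still free at 2.50 h, and the paid turnover of 0.268 M stands for 0.536 equiv of base. Now take a second flask with twice the electrophile and the other amounts as they are. I keep the paid turnover at 0.268 M, step 5 then holds 0.255 M as idle adduct, and the part reacted comes to 26.1%. The simulated run of that flask ends at 28.1%.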